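The six-membered ring C5–C10 holds the quaternary C10 (methyl C14, vinyl C1–C2) between C5 and the oxygenated C6. With vinyl carbon C1 written as an ester, C10=C5 is the alkene of a cyclohexenecarboxylate whose γ-carbon C6 bears oxygen, and the route cuts C4–C5 and C10–C14 there. In one operation a cuprate carrying C3–C4–C15 adds to C5 anti to the C6 silyloxy group and iodomethane alkylates C10 anti to the new group. The precursor is methyl (R)-3-silyloxycyclohexa-1,4-diene-1-carboxylate from quinic acid. Its spectator C7=C8 bond spares C6 from any later oxidation and receives C11–C13 and the C8 oxygen by a tethered radical cyclization.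

Key step: step 10

Remark: atoms are numbered as in the elemane skeleton (C11(=C13)–C12 on C7, C15 on C4). The target is taken as drawn, the free 6-hydroxy 12-acid and not its γ-lactone, so no acidic operation follows the formation of the acid.

Step 1
Reactants: 1 (−)-quinic acid
Product: 2 3,4-O-isopropylidenequinic acid 1,5-lactone
Conditions: 2,2-dimethoxypropane, TsOH·H2O (cat.), acetone, reflux
Reagents that add atoms: 2,2-dimethoxypropane, COC(C)(C)OC
Why: Acid-catalysed acetalization of the only cis-vicinal diol with concurrent lactonization of the carboxyl group onto the syn 5-hydroxyl should give the bicyclic lactone without touching a stereocentre.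

Step 2
Reactants: 2 3,4-O-isopropylidenequinic acid 1,5-lactone
Product: 3 methyl 3,4-O-isopropylidenequinate
Conditions: NaOMe (cat.), MeOH, 0 °C → rt
Reagents that add atoms: methanol, CO
Why: Methoxide-catalysed transesterification opens the bridged lactone to the methyl ester and frees the secondary hydroxyl on the carbon that becomes C6, the tertiary hydroxyl staying untouched.

Step 3
Reactants: 3 methyl 3,4-O-isopropylidenequinate
Product: 5 methyl (4R,5R)-4,5-(isopropylidenedioxy)-3-oxocyclohex-1-ene-1-carboxylate, via β-hydroxy ketone 4 (not isolated)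
Conditions: [C5H5NH][CrO3Cl], pyridine, 3 Å MS, CH2Cl2, rt
Reagents that add atoms: none
Why: Chlorochromate oxidation of the secondary alcohol gives β-hydroxy ketone 4, whose tertiary hydroxyl is lost by E1cB dehydration toward the α-methylene, so the enone (future C5=C10) forms regiospecifically; the carbinol stereocentre is erased on purpose and reset in step 4.

Step 4
Reactants: 5 methyl (4R,5R)-4,5-(isopropylidenedioxy)-3-oxocyclohex-1-ene-1-carboxylate
Product: 6 methyl (3S,4S,5R)-3-hydroxy-4,5-(isopropylidenedioxy)cyclohex-1-ene-1-carboxylate (all-cis)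
Conditions: NaBH4, MeOH, −20 °C → 0 °C
Reagents that add atoms: none
Why: Borohydride 1,2-reduction of the enone under substrate control should occur on the convex face opposite the cis-fused dioxolane, placing the new hydroxyl cis to the acetonide and so setting the future C6 stereocentre as in the target.

Step 5
Reactants: 6 methyl (3S,4S,5R)-3-hydroxy-4,5-(isopropylidenedioxy)cyclohex-1-ene-1-carboxylate
Product: 7 methyl (3S,4R,5R)-4,5-(isopropylidenedioxy)-3-(triisopropylsilyloxy)cyclohex-1-ene-1-carboxylate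
Conditions: i-Pr3SiOTf, 2,6-lutidine, CH2Cl2, 0 °C → rt
Reagents that add atoms: triisopropylsilyl trifluoromethanesulfonate, CC(C)[Si](C(C)C)(C(C)C)OS(=O)(=O)C(F)(F)F
Why: Silyl ether formation with the silyl triflate installs a bulky, acid-stable group that later shields one face of the enoate.

Step 6
Reactants: 7 methyl (3S,4R,5R)-4,5-(isopropylidenedioxy)-3-(triisopropylsilyloxy)cyclohex-1-ene-1-carboxylate
Product: 8 methyl (3S,4R,5R)-4,5-dihydroxy-3-(triisopropylsilyloxy)cyclohex-1-ene-1-carboxylate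
Conditions: AcOH/H2O (4:1), 50 °C
Reagents that add atoms: none
Why: Aqueous acid hydrolysis of the isopropylidene acetal should free the cis-diol while the hindered triisopropylsilyl ether survives.

Step 7
Reactants: 8 methyl (3S,4R,5R)-4,5-dihydroxy-3-(triisopropylsilyloxy)cyclohex-1-ene-1-carboxylate
Product: 9 cyclic 4,5-thionocarbonate of 8
Conditions: 1,1′-thiocarbonyldiimidazole, toluene, 80 °C
Reagents that add atoms: 1,1′-thiocarbonyldiimidazole, S=C(n1ccnc1)n1ccnc1
Why: The cis-diol condenses with the thiocarbonyl transfer reagent to the cyclic thionocarbonate, the first stage of a Corey–Winter olefination.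

Step 8
Reactants: 9 cyclic 4,5-thionocarbonate of 8
Product: 10 methyl (R)-3-(triisopropylsilyloxy)cyclohexa-1,4-diene-1-carboxylate
Conditions: 1,3-dimethyl-2-phenyl-1,3,2-diazaphospholidine, THF, 40 °C
Reagents that add atoms: none
Why: Thiophilic attack on sulfur and stereospecific syn-cycloelimination of CO2 (Corey–Winter olefination, Corey–Hopkins variant) turn the diol carbons into the C7=C8 bond under neutral conditions that should not aromatize the silyloxy diene.

Step 9
Reactants: 11 2-bromoallyl alcohol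
Product: 12 2-bromoallyl trityl ether
Conditions: Ph3CCl, Et3N, DMAP (cat.), CH2Cl2, rt
Reagents that add atoms: trityl chloride, ClC(c1ccccc1)(c1ccccc1)c1ccccc1
Why: Tritylation of the primary alcohol (SN1 etherification) gives a base-stable ether that later leaves under the same mild acid as the acetals.

Step 10
Reactants: 10 methyl (R)-3-(triisopropylsilyloxy)cyclohexa-1,4-diene-1-carboxylate; 12 2-bromoallyl trityl ether; 13 iodomethane
Product: 17 methyl (1R,5R,6R)-1-methyl-5-(triisopropylsilyloxy)-6-[3-(trityloxy)prop-1-en-2-yl]cyclohex-3-ene-1-carboxylate, via alkenyllithium 14 (not isolated), via lithium dialkenylcuprate 15 (not isolated), via lithium ester enolate 16 (not isolated)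
Conditions: 12, t-BuLi, Et2O, −78 °C; CuBr·SMe2, −78 → −40 °C; 10, THF, −78 → −30 °C; MeI, DMPU, −30 → 0 °C
Reagents that add atoms: none
Why: Cuprate 15 π-complexes the enoate of 10 and delivers the C4 unit to C5 by reductive elimination from a trivalent copper intermediate, and the ester enolate 16 is then methylated at C10 in the same flask by SN2 attack on iodomethane; the closest known reaction type is the tandem organocopper conjugate addition–enolate alkylation of γ-silyloxy cycloalkenyl esters. No ring is closed. C5 is set by the C6 stereocentre, because the cuprate enters the face opposite the bulky allylic silyloxy group. C10 is set by the new C5 stereocentre, because the C5 alkenyl group stands pseudoaxial to avoid allylic strain with the exocyclic enolate and iodomethane attacks the other face, leaving the ester cis to the C4 unit. The step needs 1,4-addition instead of deprotonation at C9 or displacement of the silyloxy group, which the soft, weakly basic cuprate at low temperature and the poor silyloxide leaving group should secure; it also needs double anti selectivity, which rests on the C6 stereocentre alone because the C7=C8 bond is isolated from the enoate.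

Step 11
Reactants: 17 methyl (1R,5R,6R)-1-methyl-5-(triisopropylsilyloxy)-6-[3-(trityloxy)prop-1-en-2-yl]cyclohex-3-ene-1-carboxylate
Product: 18 [(1R,5R,6R)-1-methyl-5-(triisopropylsilyloxy)-6-[3-(trityloxy)prop-1-en-2-yl]cyclohex-3-en-1-yl]methanol
Conditions: LiAlH4, THF, 0 °C
Reagents that add atoms: none
Why: Hydride reduction of the hindered ester to the primary alcohol leaves the silyl and trityl ethers and the alkenes untouched.

Step 12
Reactants: 18 [(1R,5R,6R)-1-methyl-5-(triisopropylsilyloxy)-6-[3-(trityloxy)prop-1-en-2-yl]cyclohex-3-en-1-yl]methanol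
Product: 19 (1R,5R,6R)-1-methyl-5-(triisopropylsilyloxy)-6-[3-(trityloxy)prop-1-en-2-yl]cyclohex-3-ene-1-carbaldehyde
Conditions: Dess–Martin periodinane, NaHCO3, CH2Cl2, 0 °C → rt
Reagents that add atoms: none
Why: Buffered Dess–Martin oxidation gives the non-enolizable aldehyde on quaternary C10 without acid that would endanger the trityl ether.

Step 13
Reactants: 19 (1R,5R,6R)-1-methyl-5-(triisopropylsilyloxy)-6-[3-(trityloxy)prop-1-en-2-yl]cyclohex-3-ene-1-carbaldehyde
Product: 20 triisopropyl{[(1R,5S,6S)-5-ethenyl-5-methyl-6-[3-(trityloxy)prop-1-en-2-yl]cyclohex-2-en-1-yl]oxy}silane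
Conditions: Ph3PCH3Br, KN(SiMe3)2, THF, 0 → 40 °C
Reagents that add atoms: methyltriphenylphosphonium bromide, C[P+](c1ccccc1)(c1ccccc1)c1ccccc1.[Br-]
Why: Wittig methylenation of the hindered aldehyde with the non-stabilized ylide creates the C1=C2 vinyl group on C10.

Step 14
Reactants: 20 triisopropyl{[(1R,5S,6S)-5-ethenyl-5-methyl-6-[3-(trityloxy)prop-1-en-2-yl]cyclohex-2-en-1-yl]oxy}silane
Product: 21 (1R,5S,6S)-5-ethenyl-5-methyl-6-[3-(trityloxy)prop-1-en-2-yl]cyclohex-2-en-1-ol
Conditions: Bu4NF, THF, rt → 40 °C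
Reagents that add atoms: none
Why: Fluoride desilylation frees the C6 allylic alcohol with its configuration unchanged, the trityl ether being inert.

Step 15
Reactants: 21 (1R,5S,6S)-5-ethenyl-5-methyl-6-[3-(trityloxy)prop-1-en-2-yl]cyclohex-2-en-1-ol
Product: 22 2-iodo-1-methoxyprop-2-en-1-yl acetal of alcohol 21 (acetal epimers)
Conditions: methoxyallene, N-iodosuccinimide, CH2Cl2, −78 → −30 °C
Reagents that add atoms: N-iodosuccinimide, O=C1CCC(=O)N1I; methoxyallene, COC=C=C
Why: Iodonium transfer to the central carbon of the electron-rich allene and capture of the methoxy-stabilized cation by the C6 hydroxyl (iodo-acetalization, the alkoxyallene version of the Ueno–Stork tether) attaches the C11–C13 unit to the C6 oxygen; the acetal carbon forms as an epimer mixture of no consequence.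

Step 16
Reactants: 22 2-iodo-1-methoxyprop-2-en-1-yl acetal of alcohol 21
Product: 24 (3aR,4S,6S,7S,7aS)-6-ethenyl-2-methoxy-6-methyl-3-methylidene-7-[3-(trityloxy)prop-1-en-2-yl]octahydro-1-benzofuran-4-ol (C2 epimers), via C8 hydroperoxide 23 (not isolated)
Conditions: Bu3SnH (slow addition), BEt3 (cat.), dry air, toluene, 0 °C → rt; then PPh3
Reagents that add atoms: dioxygen, O=O
Why: Iodine abstraction gives a vinyl radical that closes 5-exo onto C7 on the face of the C6 tether oxygen (Ueno–Stork radical cyclization), so C7 is set cis to C6–O, and the C8 radical should be captured by oxygen anti to the new C7–C11 bond (aerobic radical trapping), the hydroperoxide being reduced by PPh3.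

Step 17
Reactants: 25 L-erythrulose
Product: 26 (S)-1-(2,2-dimethyl-1,3-dioxolan-4-yl)-2-hydroxyethan-1-one
Conditions: 2,2-dimethoxypropane, TsOH·H2O (cat.), acetone, rt
Reagents that add atoms: 2,2-dimethoxypropane, COC(C)(C)OC
Why: Acetalization of the terminal vicinal diol of the ketotriol leaves the primary α-hydroxyl free and the stereocentre untouched.

Step 18
Reactants: 26 (S)-1-(2,2-dimethyl-1,3-dioxolan-4-yl)-2-hydroxyethan-1-one
Product: 27 (S)-2-(tert-butyldimethylsilyloxy)-1-(2,2-dimethyl-1,3-dioxolan-4-yl)ethan-1-one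
Conditions: t-BuMe2SiCl, imidazole, CH2Cl2, 0 °C → rt
Reagents that add atoms: tert-butyldimethylsilyl chloride, CC(C)(C)[Si](C)(C)Cl
Why: Silylation of the primary alcohol protects it from the basic ylide of the next step.

Step 19
Reactants: 27 (S)-2-(tert-butyldimethylsilyloxy)-1-(2,2-dimethyl-1,3-dioxolan-4-yl)ethan-1-one
Product: 28 (R)-tert-butyl{[2-(2,2-dimethyl-1,3-dioxolan-4-yl)prop-2-en-1-yl]oxy}dimethylsilane
Conditions: Ph3PCH3Br, KN(SiMe3)2, THF, −78 → 0 °C
Reagents that add atoms: methyltriphenylphosphonium bromide, C[P+](c1ccccc1)(c1ccccc1)c1ccccc1.[Br-]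
Why: Wittig methylenation of the ketone at low temperature should form the 1,1-disubstituted alkene without enolizing the adjacent stereocentre (the descriptor changes only because the priorities change).

Step 20
Reactants: 28 (R)-tert-butyl{[2-(2,2-dimethyl-1,3-dioxolan-4-yl)prop-2-en-1-yl]oxy}dimethylsilane
Product: 29 (R)-2-(2,2-dimethyl-1,3-dioxolan-4-yl)prop-2-en-1-ol
Conditions: Bu4NF, THF, 0 °C
Reagents that add atoms: none
Why: Fluoride desilylation frees the primary allylic alcohol.

Step 21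
Reactants: 29 (R)-2-(2,2-dimethyl-1,3-dioxolan-4-yl)prop-2-en-1-ol
Product: 31 (R)-2-(2,2-dimethyl-1,3-dioxolan-4-yl)prop-2-enoic acid, via enal 30 (not isolated)
Conditions: TEMPO (cat.), PhI(OAc)2, MeCN/H2O (1:1), rt
Reagents that add atoms: water, O
Why: Oxoammonium-catalysed oxidation takes the allylic alcohol through enal 30 and its hydrate to the acrylic acid under conditions that an acetonide tolerates.

Step 22
Reactants: 24 (3aR,4S,6S,7S,7aS)-6-ethenyl-2-methoxy-6-methyl-3-methylidene-7-[3-(trityloxy)prop-1-en-2-yl]octahydro-1-benzofuran-4-ol; 31 (R)-2-(2,2-dimethyl-1,3-dioxolan-4-yl)prop-2-enoic acid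
Product: 33 (3aR,4S,6S,7S,7aS)-6-ethenyl-2-methoxy-6-methyl-3-methylidene-7-[3-(trityloxy)prop-1-en-2-yl]octahydro-1-benzofuran-4-yl 2-[(4R)-2,2-dimethyl-1,3-dioxolan-4-yl]prop-2-enoate, via mixed anhydride 32 (not isolated)
Conditions: 31, 2,4,6-Cl3C6H2COCl, Et3N, THF, rt; then 24, DMAP, toluene, rt
Reagents that add atoms: none
Why: Yamaguchi esterification through the mixed anhydride acylates the hindered C8 hydroxyl with retention at C8 and without touching the acetals.

Step 23
Reactants: 33 C8 ester (methyl acetal, trityl ether, acetonide)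
Product: 34 (3aR,4S,6S,7S,7aS)-6-ethenyl-2-hydroxy-7-(3-hydroxyprop-1-en-2-yl)-6-methyl-3-methylideneoctahydro-1-benzofuran-4-yl (3R)-3,4-dihydroxy-2-methylidenebutanoate (lactol, C2 anomers)
Conditions: AcOH/H2O (4:1), 40 °C
Reagents that add atoms: water, O
Why: Mild aqueous acid hydrolyses the allylic methyl acetal, the terminal acetonide and the trityl ether in one operation; because C12 is still at the aldehyde oxidation level, no γ-lactone can form at this stage.

Step 24
Reactants: 34 lactol triol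
Product: 36 target, 2-[(1S,2S,3S,4S,6S)-6-{[(3R)-3,4-dihydroxy-2-methylidenebutanoyl]oxy}-4-ethenyl-2-hydroxy-3-(3-hydroxyprop-1-en-2-yl)-4-methylcyclohexyl]prop-2-enoic acid, via open-chain hydroxy enal 35 (not isolated)
Conditions: NaClO2, NaH2PO4, 2-methyl-2-butene, t-BuOH/H2O, 0 °C; work-up at pH 4–5
Reagents that add atoms: sodium chlorite, [Na+].[O-]Cl=O
Why: Chlorite oxidation of the aldehyde form 35 of the lactol (Pinnick oxidation, hypochlorite scavenged by the alkene additive) should give the acrylic acid chemoselectively beside the free alcohols and alkenes, and the buffered work-up avoids both acid-induced lactonization onto the C6 hydroxyl and base-induced loss of the side chain.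

Compound list

1 | (−)-quinic acid, (1S,3R,4S,5R)-1,3,4,5-tetrahydroxycyclohexane-1-carboxylic acid | OC(=O)[C@]1(O)C[C@@H](O)[C@@H](O)[C@H](O)C1 | starting material
2 | 3,4-O-isopropylidenequinic acid 1,5-lactone | O[C@@]12C[C@H]3OC(C)(C)O[C@H]3[C@@H](C1)OC2=O | intermediate
3 | methyl 3,4-O-isopropylidenequinate | COC(=O)[C@]1(O)C[C@H]2OC(C)(C)O[C@H]2[C@H](O)C1 | intermediate
4 | methyl 5-dehydro-3,4-O-isopropylidenequinate (β-hydroxy ketone) | COC(=O)[C@]1(O)C[C@H]2OC(C)(C)O[C@H]2C(=O)C1 | intermediate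
5 | methyl (4R,5R)-4,5-(isopropylidenedioxy)-3-oxocyclohex-1-ene-1-carboxylate | COC(=O)C1=CC(=O)[C@@H]2OC(C)(C)O[C@@H]2C1 | intermediate
6 | methyl (3S,4S,5R)-3-hydroxy-4,5-(isopropylidenedioxy)cyclohex-1-ene-1-carboxylate (all-cis) | COC(=O)C1=C[C@H](O)[C@@H]2OC(C)(C)O[C@@H]2C1 | intermediate
7 | methyl (3S,4R,5R)-4,5-(isopropylidenedioxy)-3-(triisopropylsilyloxy)cyclohex-1-ene-1-carboxylate | COC(=O)C1=C[C@H](O[Si](C(C)C)(C(C)C)C(C)C)[C@@H]2OC(C)(C)O[C@@H]2C1 | intermediate
8 | methyl (3S,4R,5R)-4,5-dihydroxy-3-(triisopropylsilyloxy)cyclohex-1-ene-1-carboxylate | COC(=O)C1=C[C@H](O[Si](C(C)C)(C(C)C)C(C)C)[C@H](O)[C@H](O)C1 | intermediate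
9 | cyclic 4,5-thionocarbonate of 8 | COC(=O)C1=C[C@H](O[Si](C(C)C)(C(C)C)C(C)C)[C@@H]2OC(=S)O[C@@H]2C1 | intermediate
10 | methyl (R)-3-(triisopropylsilyloxy)cyclohexa-1,4-diene-1-carboxylate (precursor of the key step) | COC(=O)C1=C[C@H](O[Si](C(C)C)(C(C)C)C(C)C)C=CC1 | intermediate
11 | 2-bromoallyl alcohol (2-bromoprop-2-en-1-ol) | C=C(Br)CO | starting material
12 | 2-bromoallyl trityl ether | C=C(Br)COC(c1ccccc1)(c1ccccc1)c1ccccc1 | intermediate
13 | iodomethane | CI | starting material
14 | [3-(trityloxy)prop-1-en-2-yl]lithium | [Li]C(=C)COC(c1ccccc1)(c1ccccc1)c1ccccc1 | intermediate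
15 | lithium bis[3-(trityloxy)prop-1-en-2-yl]cuprate | [Li+].C=C(COC(c1ccccc1)(c1ccccc1)c1ccccc1)[Cu-]C(=C)COC(c1ccccc1)(c1ccccc1)c1ccccc1 | intermediate
16 | lithium ester enolate formed by alkenyl transfer to C5 of 10 | COC(O[Li])=C1CC=C[C@@H](O[Si](C(C)C)(C(C)C)C(C)C)[C@@H]1C(=C)COC(c1ccccc1)(c1ccccc1)c1ccccc1 | intermediate
17 | methyl (1R,5R,6R)-1-methyl-5-(triisopropylsilyloxy)-6-[3-(trityloxy)prop-1-en-2-yl]cyclohex-3-ene-1-carboxylate (product of the key step) | COC(=O)[C@]1(C)CC=C[C@@H](O[Si](C(C)C)(C(C)C)C(C)C)[C@@H]1C(=C)COC(c1ccccc1)(c1ccccc1)c1ccccc1 | intermediate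
18 | [(1R,5R,6R)-1-methyl-5-(triisopropylsilyloxy)-6-[3-(trityloxy)prop-1-en-2-yl]cyclohex-3-en-1-yl]methanol | OC[C@]1(C)CC=C[C@@H](O[Si](C(C)C)(C(C)C)C(C)C)[C@@H]1C(=C)COC(c1ccccc1)(c1ccccc1)c1ccccc1 | intermediate
19 | (1R,5R,6R)-1-methyl-5-(triisopropylsilyloxy)-6-[3-(trityloxy)prop-1-en-2-yl]cyclohex-3-ene-1-carbaldehyde | O=C[C@]1(C)CC=C[C@@H](O[Si](C(C)C)(C(C)C)C(C)C)[C@@H]1C(=C)COC(c1ccccc1)(c1ccccc1)c1ccccc1 | intermediate
20 | triisopropyl{[(1R,5S,6S)-5-ethenyl-5-methyl-6-[3-(trityloxy)prop-1-en-2-yl]cyclohex-2-en-1-yl]oxy}silane | C=C[C@]1(C)CC=C[C@@H](O[Si](C(C)C)(C(C)C)C(C)C)[C@@H]1C(=C)COC(c1ccccc1)(c1ccccc1)c1ccccc1 | intermediate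
21 | (1R,5S,6S)-5-ethenyl-5-methyl-6-[3-(trityloxy)prop-1-en-2-yl]cyclohex-2-en-1-ol | C=C[C@]1(C)CC=C[C@@H](O)[C@@H]1C(=C)COC(c1ccccc1)(c1ccccc1)c1ccccc1 | intermediate
22 | 2-iodo-1-methoxyprop-2-en-1-yl acetal of alcohol 21 (acetal epimers) | C=C[C@]1(C)CC=C[C@@H](OC(OC)C(I)=C)[C@@H]1C(=C)COC(c1ccccc1)(c1ccccc1)c1ccccc1 | intermediate
23 | C8 hydroperoxide corresponding to 24 (OOH in place of OH) | C=C[C@]1(C)C[C@H](OO)[C@H]2C(=C)C(OC)O[C@H]2[C@@H]1C(=C)COC(c1ccccc1)(c1ccccc1)c1ccccc1 | intermediate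
24 | (3aR,4S,6S,7S,7aS)-6-ethenyl-2-methoxy-6-methyl-3-methylidene-7-[3-(trityloxy)prop-1-en-2-yl]octahydro-1-benzofuran-4-ol (C2 epimers; C6–O and C7–C11 cis, C8–OH trans to C7–C11) | C=C[C@]1(C)C[C@H](O)[C@H]2C(=C)C(OC)O[C@H]2[C@@H]1C(=C)COC(c1ccccc1)(c1ccccc1)c1ccccc1 | intermediate
25 | L-erythrulose, (S)-1,3,4-trihydroxybutan-2-one | OCC(=O)[C@@H](O)CO | starting material
26 | (S)-1-(2,2-dimethyl-1,3-dioxolan-4-yl)-2-hydroxyethan-1-one | OCC(=O)[C@@H]1COC(C)(C)O1 | intermediate
27 | (S)-2-(tert-butyldimethylsilyloxy)-1-(2,2-dimethyl-1,3-dioxolan-4-yl)ethan-1-one | CC(C)(C)[Si](C)(C)OCC(=O)[C@@H]1COC(C)(C)O1 | intermediate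
28 | (R)-tert-butyl{[2-(2,2-dimethyl-1,3-dioxolan-4-yl)prop-2-en-1-yl]oxy}dimethylsilane | CC(C)(C)[Si](C)(C)OCC(=C)[C@@H]1COC(C)(C)O1 | intermediate
29 | (R)-2-(2,2-dimethyl-1,3-dioxolan-4-yl)prop-2-en-1-ol | OCC(=C)[C@@H]1COC(C)(C)O1 | intermediate
30 | (R)-2-(2,2-dimethyl-1,3-dioxolan-4-yl)prop-2-enal | O=CC(=C)[C@@H]1COC(C)(C)O1 | intermediate
31 | (R)-2-(2,2-dimethyl-1,3-dioxolan-4-yl)prop-2-enoic acid | OC(=O)C(=C)[C@@H]1COC(C)(C)O1 | intermediate
32 | mixed anhydride of 31 with 2,4,6-trichlorobenzoic acid | C=C(C(=O)OC(=O)c1c(Cl)cc(Cl)cc1Cl)[C@@H]1COC(C)(C)O1 | intermediate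
33 | (3aR,4S,6S,7S,7aS)-6-ethenyl-2-methoxy-6-methyl-3-methylidene-7-[3-(trityloxy)prop-1-en-2-yl]octahydro-1-benzofuran-4-yl 2-[(4R)-2,2-dimethyl-1,3-dioxolan-4-yl]prop-2-enoate (C2 epimers) | C=C[C@]1(C)C[C@H](OC(=O)C(=C)[C@@H]3COC(C)(C)O3)[C@H]2C(=C)C(OC)O[C@H]2[C@@H]1C(=C)COC(c1ccccc1)(c1ccccc1)c1ccccc1 | intermediate
34 | (3aR,4S,6S,7S,7aS)-6-ethenyl-2-hydroxy-7-(3-hydroxyprop-1-en-2-yl)-6-methyl-3-methylideneoctahydro-1-benzofuran-4-yl (3R)-3,4-dihydroxy-2-methylidenebutanoate (lactol, C2 anomers) | C=C[C@]1(C)C[C@H](OC(=O)C(=C)[C@@H](O)CO)[C@H]2C(=C)C(O)O[C@H]2[C@@H]1C(=C)CO | intermediate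
35 | open-chain tautomer of 34, the 12-aldehyde with free C6 hydroxyl | C=C[C@]1(C)C[C@H](OC(=O)C(=C)[C@@H](O)CO)[C@@H](C(=C)C=O)[C@@H](O)[C@@H]1C(=C)CO | intermediate
36 | 2-[(1S,2S,3S,4S,6S)-6-{[(3R)-3,4-dihydroxy-2-methylidenebutanoyl]oxy}-4-ethenyl-2-hydroxy-3-(3-hydroxyprop-1-en-2-yl)-4-methylcyclohexyl]prop-2-enoic acid (5S,6S,7S,8S,10S in elemane numbering) | C=C[C@]1(C)C[C@H](OC(=O)C(=C)[C@@H](O)CO)[C@@H](C(=C)C(=O)O)[C@@H](O)[C@@H]1C(=C)CO | target

Total number of steps: 24 (main line 1–8, 10–16 and 22–24; cuprate source in step 9; side-chain acid in steps 17–21). Longest linear sequence: 18 steps (1–8, 10–16, 22–24).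

Steps most likely to fail

The key step (step 10) may suffer from slow 1,4-addition to the trisubstituted enoate, from deprotonation at C9 followed by loss of silanol (aromatization of the diene), or from incomplete facial control when the copper-containing enolate is methylated. The fallback separates the two bond formations. It sets out from 10. The alkenylcopper–BF3 reagent (12, t-BuLi, CuI, BF3·OEt2, Et2O, −78 °C; Lewis-acid-promoted conjugate addition, fast with enoates and weakly basic), followed by a protic quench, should give methyl (5R,6S)-5-(triisopropylsilyloxy)-6-[3-(trityloxy)prop-1-en-2-yl]cyclohex-3-ene-1-carboxylate F1. Deprotonation with LiN(i-Pr)2 in THF/DMPU at −78 °C and methylation of the copper-free enolate with MeI anti to the C5 substituent brings the material back to 17.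

The tether installation (step 15) may fail if the hindered C6 alcohol does not capture the iodinated oxocarbenium ion, or if the electrophile attacks the 1,1-disubstituted C3=C4 alkene; the vinyl radical of step 16 is then not available. The fallback is the classical two-carbon tether with late introduction of C13. It sets out from 21. Ethyl vinyl ether and N-bromosuccinimide should give the 2-bromo-1-ethoxyethyl acetal of 21 F2. Tin hydride/air cyclization through an alkyl radical gives the C8 hydroperoxide of the saturated ethyl acetal F3 and, after PPh3, the 2-ethoxy alcohol lacking the 3-methylidene group F4. Yamaguchi esterification with 31 (through 32) gives the ester of F4 with acid 31 F5, and aqueous acetic acid the saturated lactol triol F6. Mannich-type α-methylenation of its aldehyde form (aqueous formaldehyde, pyrrolidine, propionic acid, i-PrOH, 45 °C) rejoins the route at 34.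

The radical cyclization–oxygenation (step 16) may show poor facial selectivity when oxygen captures the C8 radical, so that the C8 epimer accompanies 24. The fallback makes the two epimers converge. It sets out from 22: the epimeric alcohol formed in the same operation, the C8 epimer of 24 F7, is esterified with acid 31 under Mitsunobu conditions (PPh3, i-PrO2CN=NCO2i-Pr, toluene, 0 °C → rt), which inverts C8 and rejoins the route at 33, while 24 itself continues through step 22.

Further compounds

F1 | step 10 | methyl (5R,6S)-5-(triisopropylsilyloxy)-6-[3-(trityloxy)prop-1-en-2-yl]cyclohex-3-ene-1-carboxylate (C1 epimers) | COC(=O)C1CC=C[C@@H](O[Si](C(C)C)(C(C)C)C(C)C)[C@@H]1C(=C)COC(c1ccccc1)(c1ccccc1)c1ccccc1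
F2 | step 15 | 2-bromo-1-ethoxyethyl acetal of 21 (acetal epimers) | C=C[C@]1(C)CC=C[C@@H](OC(CBr)OCC)[C@@H]1C(=C)COC(c1ccccc1)(c1ccccc1)c1ccccc1
F3 | step 15 | C8 hydroperoxide of the saturated ethyl acetal | C=C[C@]1(C)C[C@H](OO)[C@H]2CC(OCC)O[C@H]2[C@@H]1C(=C)COC(c1ccccc1)(c1ccccc1)c1ccccc1
F4 | step 15 | (3aR,4S,6S,7S,7aS)-2-ethoxy-6-ethenyl-6-methyl-7-[3-(trityloxy)prop-1-en-2-yl]octahydro-1-benzofuran-4-ol (2-ethoxy alcohol lacking the 3-methylidene group) | C=C[C@]1(C)C[C@H](O)[C@H]2CC(OCC)O[C@H]2[C@@H]1C(=C)COC(c1ccccc1)(c1ccccc1)c1ccccc1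
F5 | step 15 | ester of F4 with acid 31 | C=C[C@]1(C)C[C@H](OC(=O)C(=C)[C@@H]3COC(C)(C)O3)[C@H]2CC(OCC)O[C@H]2[C@@H]1C(=C)COC(c1ccccc1)(c1ccccc1)c1ccccc1
F6 | step 15 | saturated lactol triol, (3aR,4S,6S,7S,7aS)-6-ethenyl-2-hydroxy-7-(3-hydroxyprop-1-en-2-yl)-6-methyloctahydro-1-benzofuran-4-yl (3R)-3,4-dihydroxy-2-methylidenebutanoate | C=C[C@]1(C)C[C@H](OC(=O)C(=C)[C@@H](O)CO)[C@H]2CC(O)O[C@H]2[C@@H]1C(=C)CO
F7 | step 16 | C8 epimer of 24, (3aR,4R,6S,7S,7aS)-6-ethenyl-2-methoxy-6-methyl-3-methylidene-7-[3-(trityloxy)prop-1-en-2-yl]octahydro-1-benzofuran-4-ol | C=C[C@]1(C)C[C@@H](O)[C@H]2C(=C)C(OC)O[C@H]2[C@@H]1C(=C)COC(c1ccccc1)(c1ccccc1)c1ccccc1
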